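## The problem

The target is a guaiane: a cyclopentenone (C1–C5, ketone at C3, methyl on C4, C4=C5) fused through C1 and C5 to a cycloheptane (C5–C10 and C1). Four stereocentres lie on the seven-membered ring, with H-1, the C10 methyl, the C7 side chain and the C8 oxygen all on one face. The 1,10 pair and the 7,8 pair are therefore each cis, but C9 on one side and C5/C6 on the other keep the pairs apart. Control inside each pair is straightforward (C1 and C10 are neighbours; C8 can follow C7 by hydride delivery anti to the bulky C11 group), whereas the relay between the pairs is remote and can only come from ring conformation. The tetrasubstituted enone must be placed at C4=C5 and not at C1=C2, and once it exists H-1 is a γ-hydrogen that base can remove through the dienolate. The methacrylate will not survive hydrides, boranes or organometallic reagents, the tertiary acetate can ionise or eliminate, and any intermediate with a C8 ketone and an oxygen on C11 is an aldol that can revert or dehydrate. The structural feature that opens the plan is that C6, C7 and oxygen-bearing C8 together with C3, C4 and C5 form a 3-oxy-1,5-diene if C8 is bonded to C3 and C6 is not yet bonded to C5. That isomer is a 2-alkenylbicyclo[3.2.1]oct-6-en-2-ol in which C1 and C10 are already fixed as a bridgehead and its methyl-bearing neighbour.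

## Retrosynthesis

Bicyclo[3.2.1]octenes are numbered so that C2 carries the ester or oxygen function; hydroazulenes carry guaiane numbering.

**Esters.** The two ester C–O bonds of 29 are cut first, giving diol 27 by way of mono-ester 28. Both acyl groups are fragile, so they are added last; this also lets the secondary C8 hydroxyl be acylated before the tertiary C11 hydroxyl purely on reactivity. The forward steps need only chemoselective acylation and no base strong enough to touch H-1.

**Enone.** The C3 carbonyl and the C4=C5 unsaturation of 27 (through its bis-silyl ether 26) are traced back to ketone 24 and then to the trisubstituted C3=C4 alkene of 22. A direct ene-type oxygenation of that alkene would be shorter, but it would have to choose between H-5 and the C2 hydrogens. Hydroboration places oxygen on C3 without ambiguity, and dehydrogenation through the more substituted enol ether 25 then places the double bond. The precursor 22 has no carbonyl group and a cyclopentene that is inert to everything before it.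

**C7 and C8.** The C8–H bond of alcohol 21 is cut to ketone 20, and the C7–H bond of 20 to the silyl enol ether 19. This is preferred to any plan that sets C8 first, because a bulky hydride anti to the C11 group gives exactly the cis 7,8 relationship required. C7 itself must then be set by protonation under equilibrating conditions, where the epimer with both the C10 methyl and the side chain equatorial should win. The forward reactions must avoid loss of the β-oxygen from the enolate.

**Key disconnection.** In 19 the C5–C6 bond is cut and the C3–C8 bond restored, which gives diol 16. This removes the seven-membered ring and the C5 stereocentre in one operation. It is chosen over an end-to-end closure of the cycloheptane because the ring exchange is driven by strain release and enolate formation, and because it delivers the enolate regiodefined at C7–C8 with C11 already attached. The forward step needs the alkenyl group syn to the alkene bridge and a C11 oxygen that cannot act as a leaving group. C11 is therefore carried as a free hydroxyl and rearranged as its alkoxide.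

**Alkenyl addition.** The C2–alkenyl bond of 16 is cut to ketone 12 and the dilithio alkenyl alkoxide 15, which comes from hydrazone 14 and the hydroxy ketone 13. Making 15 by a Shapiro reaction avoids protecting-group steps and gives a reagent whose β-oxygen is already an alkoxide. The addition must occur from the endo face of 12; this is the least secure point of the front end and has a stereocomplementary fallback.

**Ketone.** The carbonyl of 12 is traced to the carboxyl of acid 9 and ester 8 by Curtius degradation. The cut is accepted because the ester is what makes the cycloaddition below possible, and the degradation costs two steps without touching a stereocentre.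

**C7 methyl of the bicycle.** The methyl–C7 bond of 8 is cut to enol triflate 7 and silyl enol ether 6. Carrying the methyl group on the diene itself would mean working with an equilibrating mixture of positional isomers and an uncertain choice between two similar double bonds. An oxygen substituent makes one double bond decisively the more nucleophilic and is exchanged for methyl in two reliable steps.

**Bicycle.** Diene ester 6 is cut at C1–C2 and C4–C5 to silyloxy diene 2 and vinyldiazo ester 4, by way of the divinylcyclopropane 5. One catalytic step forms two C–C bonds and three stereocentres, among them C1 and C10 of the target. The components come from enone 1 and ester 3 in one step each. The forward reaction must cyclopropanate the enol ether double bond with high enantioselectivity and rearrange through the boat.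

## Roads not taken

Alternative 1: An allenic Pauson–Khand reaction would cut C1–C5, C2–C3 and C3–C4 and start from the open-chain allene-yne A2. With [Rh(CO)2Cl]2 under CO the alkyne, the distal allene double bond and CO would combine to give dienone A1, closing both rings at once. Its merits are real. The C3 carbonyl, the C4 methyl and the C4=C5 bond appear in their final places in one step, which costs four steps in the chosen plan. C7 and C8 are set in open-chain chemistry, so the C7 equilibration is avoided. The weak point is that A1 still holds a C1=C10 double bond. The target needs H-1 cis to the C10 methyl, which is an anti addition of hydrogen across a tetrasubstituted alkene that is the γ,δ-bond of a dienone. Catalytic hydrogenation adds syn, and a conjugate reduction would have to set two centres guided only by remote groups. The chosen plan is longer for the enone but fixes C1 and C10 together in the first ring-forming step by catalyst control and pericyclic geometry.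

Alternative 2: A Prins closure would cut C7–C8 and start from the cyclopentenone aldehyde A4, which already holds C1 and C10. In aqueous H2SO4 the prenyl alkene would attack the protonated aldehyde, and water would capture the tertiary C11 cation to give diol A3, which is compound 27 of the chosen route. If it worked with the right stereochemistry this road would be far shorter than the chosen one, with no protecting groups and two steps from the target; that advantage is conceded. Its weakness is control. Two new centres (C7, C8) must form cis to each other and in the right sense to remote C1 and C10 in a medium-ring cation–alkene closure with no clear conformational bias. The C11 cation can also lose a proton or accept a hydride shift from C7, and the acid can scramble H-1 through the dienol. Against the brevity, the chosen plan sets a ketone reduction of predictable sense for the 7,8 pair and intermediates at which errors can be detected and corrected.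

Alternative 3: A vinylcarbenoid (4+3) cycloaddition could build the seven-membered ring directly from the exocyclic diene A6 and the silyloxy vinyldiazo ester A7. With Rh2(R-PTAD)4, cyclopropanation of C5=C6 and Cope rearrangement would form C6–C7 and C9–C10 and give A5. This uses the same catalytic pericyclic logic as the chosen plan, but in a single ring-forming event that also installs the C8 oxygen and a C7 ester. The β-keto ester oxidation level avoids the β-elimination problem, and the step count would probably be equal or lower. The weak points are three. The stereocentres of A6 at C3 and C4 must be made and are later destroyed, and they may mismatch the catalyst. The C1=C5 alkene of A5 must be moved to C4=C5, which creates H-1 by γ-protonation of a dienolate under thermodynamic control. The ester must be turned into C(CH3)2O next to an enolisable centre. The chosen plan never sets C1 by protonation, since C1 and C10 are locked in a rigid bicycle from the start; it pays for this with the C7 equilibration and a longer enone sequence.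

Key step: step 10

Remark: endo means syn to the C6=C7 bridge of the bicycle and exo syn to C8; β is the face of H-1 in the target. The sense of induction of Rh2(R-DOSP)4, dirhodium tetrakis[(R)-N-(4-dodecylphenylsulfonyl)prolinate], is assumed to follow its behaviour with styrene and simple dienes; Rh2(S-DOSP)4 would be used if the opposite sense were found.

## Route

Step 1
Reactants: 1 cyclopent-2-en-1-one
Product: 2 2-(tert-butyldimethylsilyloxy)cyclopenta-1,3-diene
Conditions: TBSOTf, Et3N, Et2O, 0 °C; used at once and kept cold
Reagents that add atoms: tert-butyldimethylsilyl trifluoromethanesulfonate, CC(C)(C)[Si](C)(C)OS(=O)(=O)C(F)(F)F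
Why: Soft enolisation with O-silylation at the α' position of an enone gives the cross-conjugated 2-silyloxy diene; the silyloxy group marks the ring carbon that will later carry the C4 methyl of the target and makes one double bond clearly the more electron-rich.

Step 2
Reactants: 3 methyl (E)-pent-3-enoate
Product: 4 methyl (E)-2-diazopent-3-enoate
Conditions: 4-acetamidobenzenesulfonyl azide, DBU, MeCN, 0 °C
Reagents that add atoms: 4-acetamidobenzenesulfonyl azide, CC(=O)Nc1ccc(cc1)S(=O)(=O)N=[N+]=[N-]
Why: Diazo transfer to the dienolate of a β,γ-unsaturated ester is the usual entry to vinyldiazoacetates; the E alkene is retained and the product is used cold and soon because such diazo esters cyclise to pyrazoles on standing.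

Step 3
Reactants: 2 2-(tert-butyldimethylsilyloxy)cyclopenta-1,3-diene; 4 methyl (E)-2-diazopent-3-enoate
Product: 6 methyl 7-(tert-butyldimethylsilyloxy)-4-endo-methylbicyclo[3.2.1]octa-2,6-diene-2-carboxylate, via divinylcyclopropane 5 (not isolated)
Conditions: Rh2(R-DOSP)4 (1 mol %), hexanes, −78 → 23 °C, slow addition of 4 to 2 (3 equiv)
Reagents that add atoms: none
Why: Tandem cyclopropanation/Cope rearrangement, a formal (4+3) cycloaddition: the electrophilic donor/acceptor carbenoid attacks the unsubstituted terminus of the enol ether double bond, so the silyloxy-bearing carbon becomes C7, and cyclopropane 5 rearranges through the only available boat, which places the methyl of the E-propenyl group endo at C4. The catalyst sets the absolute configuration in the cyclopropanation and the second bridgehead follows from the bicyclic constraint.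

Step 4
Reactants: 6 methyl 7-(tert-butyldimethylsilyloxy)-4-endo-methylbicyclo[3.2.1]octa-2,6-diene-2-carboxylate
Product: 7 methyl 4-endo-methyl-7-(trifluoromethylsulfonyloxy)bicyclo[3.2.1]octa-2,6-diene-2-carboxylate
Conditions: CsF, PhNTf2, DME, 23 °C
Reagents that add atoms: N-phenylbis(trifluoromethanesulfonimide), O=S(=O)(N(c1ccccc1)S(=O)(=O)C(F)(F)F)C(F)(F)F
Why: Fluoride cleaves the silyl enol ether to a regiodefined caesium enolate (the bridgehead side cannot enolise), which is O-sulfonylated in the same flask; no stereocentre is involved.

Step 5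
Reactants: 7 methyl 4-endo-methyl-7-(trifluoromethylsulfonyloxy)bicyclo[3.2.1]octa-2,6-diene-2-carboxylate
Product: 8 methyl 4-endo,7-dimethylbicyclo[3.2.1]octa-2,6-diene-2-carboxylate
Conditions: Me2Zn, Pd(PPh3)4 (5 mol %), THF, 0 → 23 °C
Reagents that add atoms: dimethylzinc, C[Zn]C
Why: Negishi coupling of an alkenyl triflate with a methylzinc reagent; the enoate is inert to Me2Zn, and the methyl group now sits exactly where step 3 placed the oxygen.

Step 6
Reactants: 8 methyl 4-endo,7-dimethylbicyclo[3.2.1]octa-2,6-diene-2-carboxylate
Product: 9 4-endo,7-dimethylbicyclo[3.2.1]octa-2,6-diene-2-carboxylic acid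
Conditions: LiOH·H2O, THF/MeOH/H2O, 45 °C; then 1 M HCl to pH 3
Reagents that add atoms: lithium hydroxide, [Li+].[OH-]
Why: Saponification of a conjugated ester; hydroxide is too weak to remove the γ-hydrogen at C4, so the endo methyl is kept.

Step 7
Reactants: 9 4-endo,7-dimethylbicyclo[3.2.1]octa-2,6-diene-2-carboxylic acid
Product: 12 (1R,4S,5R)-4,7-dimethylbicyclo[3.2.1]oct-6-en-2-one, via acyl azide 10 (not isolated), via vinyl isocyanate 11 (not isolated)
Conditions: DPPA, Et3N, toluene, 23 → 85 °C; then 1 M HCl, THF, 23 °C
Reagents that add atoms: water, O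
Why: Curtius rearrangement of an α,β-unsaturated acid gives a vinyl isocyanate whose hydrolysis runs through the carbamic acid and enamine to the ketone, so the carboxyl carbon is excised and C2 becomes the carbonyl; the bridgehead α-carbon cannot enolise and C4 is not touched.

Step 8
Reactants: 13 3-hydroxy-3-methylbutan-2-one
Product: 14 (E)-N'-(3-hydroxy-3-methylbutan-2-ylidene)-2,4,6-triisopropylbenzenesulfonohydrazide
Conditions: 2,4,6-triisopropylbenzenesulfonohydrazide, HCl (cat.), MeOH, 23 °C
Reagents that add atoms: 2,4,6-triisopropylbenzenesulfonohydrazide, CC(C)c1cc(C(C)C)c(c(c1)C(C)C)S(=O)(=O)NN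
Why: Condensation of a methyl ketone with an arenesulfonyl hydrazide; the sulfonamide nitrogen settles anti to the tertiary carbinol carbon, the geometry needed for deprotonation of the methyl group.

Step 9
Reactants: 14 (E)-N'-(3-hydroxy-3-methylbutan-2-ylidene)-2,4,6-triisopropylbenzenesulfonohydrazide; 12 (1R,4S,5R)-4,7-dimethylbicyclo[3.2.1]oct-6-en-2-one
Product: 16 (1R,2S,4S,5R)-2-(3-hydroxy-3-methylbut-1-en-2-yl)-4,7-dimethylbicyclo[3.2.1]oct-6-en-2-ol, via dilithio alkenyl alkoxide 15 (not isolated)
Conditions: 14 (2.5 equiv), n-BuLi (3.05 equiv per 14), THF, −78 → 0 °C; CeCl3 (anhydrous), −78 °C; then 12, −78 → −40 °C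
Reagents that add atoms: none
Why: Shapiro reaction (the trianion loses sulfinate and N2 to give alkenyllithium 15, whose β-oxygen is an alkoxide and cannot be eliminated) followed by 1,2-addition of the organocerium reagent to the ketone. The hindered reagent is expected to attack C2 from the endo (equatorial) side, because the exo trajectory is flanked by the axial hydrogen on C4 and the inward hydrogen on C8; this places the alkenyl group syn to the C6=C7 bridge and the hydroxyl exo.

Step 10
Reactants: 16 (1R,2S,4S,5R)-2-(3-hydroxy-3-methylbut-1-en-2-yl)-4,7-dimethylbicyclo[3.2.1]oct-6-en-2-ol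
Product: 19 8,11-bis(triethylsilyloxy)-1βH,5βH,10αH-guaia-3,7-diene, via dipotassium dialkoxide 17 (not isolated), via dipotassium enolate alkoxide 18 (not isolated)
Conditions: KH (3 equiv), 18-crown-6 (2.2 equiv), THF, 0 → 50 °C; then TESCl, Et3N, −78 → 0 °C
Reagents that add atoms: chlorotriethylsilane, CC[Si](Cl)(CC)CC
Why: KH removes both hydroxyl protons and the C2 alkoxide drives a [3,3] sigmatropic shift of the 3-oxido-1,5-diene CH2=C–C2–C1–C7=C6: the alkenyl CH2 bonds to C6 and the C1–C2 bond breaks, which in guaiane numbering makes C5–C6, cuts C3–C8 and leaves the C7=C8 enolate. The closest known reaction type is the anionic oxy-Cope rearrangement of 2-alkenylbicyclo[2.2.2]oct-5-en-2-ols and 2-alkenylnorbornenols to cis-fused bicyclic enolates. The seven-membered ring closes by sigmatropic ring exchange through a boat-shaped six-atom array and not by an end-to-end cyclisation, while the five-membered ring is the cyclopentene of the bicycle carried over intact. The one new stereocentre, C5, is fixed by the framework: the endo alkenyl terminus can reach C6 only on the face turned toward the three-carbon bridge, which gives the cis ring fusion with H-1, and C1 and C10 are not touched. The step needs [3,3] selectivity over a [1,3] shift or fragmentation and an enolate that does not decompose; the first is secured by the endo alkenyl group (only this epimer brings the two alkene ends within bonding distance) and by release of bridged-ring strain, the second by keeping the C11 oxygen as an alkoxide, which cannot be expelled from the β-position as an ether could. Silylation of both oxygens then stores the enolate regiodefined at C7–C8 and prevents the retro-aldol loss of acetone that a free aldolate would invite.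

Step 11
Reactants: 19 8,11-bis(triethylsilyloxy)-1βH,5βH,10αH-guaia-3,7-diene
Product: 20 11-(triethylsilyloxy)-1βH,5βH,7αH,10αH-guai-3-en-8-one
Conditions: K2CO3 (0.5 equiv), MeOH, 0 → 23 °C
Reagents that add atoms: none
Why: Methanolysis of the silyl enol ether (the tertiary alkyl silyl ether is far slower) releases the ketone in a medium that keeps C7 in equilibrium through its enolate. The epimer with the side chain β should be favoured because only it can hold both the C10 methyl and the C(CH3)2OSiEt3 group equatorial in one chair-like conformer of the cis-fused ring; kinetic protonation from the open convex face would give the other epimer, which is why equilibrating conditions are chosen.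

Step 12
Reactants: 20 11-(triethylsilyloxy)-1βH,5βH,7αH,10αH-guai-3-en-8-one
Product: 21 11-(triethylsilyloxy)-1βH,5βH,7αH,8αH,10αH-guai-3-en-8-ol
Conditions: LiBH(s-Bu)3 (L-Selectride), THF, −78 °C; then H2O
Reagents that add atoms: none
Why: Reduction of a 2-substituted cycloalkanone with a bulky borohydride: hydride arrives anti to the quaternary C11 group on C7, so the new hydroxyl is cis to the side chain (8β); at −78 °C the β-silyloxy ketone is not enolised.

Step 13
Reactants: 21 11-(triethylsilyloxy)-1βH,5βH,7αH,8αH,10αH-guai-3-en-8-ol
Product: 22 8β,11-bis(triethylsilyloxy)-1βH,5βH,7αH,10αH-guai-3-ene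
Conditions: TESOTf, 2,6-lutidine, CH2Cl2, −78 → 0 °C
Reagents that add atoms: triethylsilyl trifluoromethanesulfonate, CC[Si](CC)(CC)OS(=O)(=O)C(F)(F)F
Why: Silylation of a hindered secondary alcohol with a silyl triflate; both oxygens now carry the same group and can be freed together at the end.

Step 14
Reactants: 22 8β,11-bis(triethylsilyloxy)-1βH,5βH,7αH,10αH-guai-3-ene
Product: 23 8β,11-bis(triethylsilyloxy)-1βH,4βH,5βH,7αH,10αH-guaian-3β-ol
Conditions: BH3·SMe2, THF, 0 → 23 °C; then aq. NaOH, H2O2, 0 °C
Reagents that add atoms: hydrogen peroxide, OO
Why: Hydroboration–oxidation of a trisubstituted alkene puts boron and then oxygen on the less substituted C3; syn addition from the convex face of the cyclopentene is expected, but both new centres are erased in the next two steps.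

Step 15
Reactants: 23 8β,11-bis(triethylsilyloxy)-1βH,4βH,5βH,7αH,10αH-guaian-3β-ol
Product: 24 8β,11-bis(triethylsilyloxy)-1βH,4βH,5βH,7αH,10αH-guaian-3-one
Conditions: Dess–Martin periodinane, NaHCO3, CH2Cl2, 23 °C
Reagents that add atoms: none
Why: Oxidation of a secondary alcohol to the ketone with a hypervalent iodine reagent under buffered conditions; the configuration at C4 is of no consequence.

Step 16
Reactants: 24 8β,11-bis(triethylsilyloxy)-1βH,4βH,5βH,7αH,10αH-guaian-3-one
Product: 26 8β,11-bis(triethylsilyloxy)-1βH,7αH,10αH-guai-4-en-3-one, via trimethylsilyl enol ether 25 (not isolated)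
Conditions: TMSCl, NaI, Et3N, MeCN, 23 °C; pentane extraction; then Pd(OAc)2 (1.1 equiv), MeCN, 23 °C
Reagents that add atoms: none
Why: Saegusa–Ito oxidation: equilibrating silylation gives the more substituted C3=C4 enol ether 25, Pd(OAc)2 adds to C4 from the convex face and β-hydride elimination takes the syn H-5, which places the double bond at C4=C5. Any exocyclic isomer should be drawn into the endocyclic tetrasubstituted enone by palladium hydride re-addition, and C1 and C10 are not touched.

Step 17
Reactants: 26 8β,11-bis(triethylsilyloxy)-1βH,7αH,10αH-guai-4-en-3-one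
Product: 27 8β,11-dihydroxy-1βH,7αH,10αH-guai-4-en-3-one
Conditions: HF·pyridine, pyridine, THF, 0 → 23 °C
Reagents that add atoms: none
Why: Fluoride cleavage of both triethylsilyl ethers under buffered acidic conditions, which avoids the base-mediated dienolate epimerisation of H-1.

Step 18
Reactants: 27 8β,11-dihydroxy-1βH,7αH,10αH-guai-4-en-3-one
Product: 28 11-hydroxy-8β-(2-methylprop-2-enoyloxy)-1βH,7αH,10αH-guai-4-en-3-one
Conditions: methacrylic anhydride, Et3N, DMAP (cat.), BHT (trace), CH2Cl2, 0 → 23 °C
Reagents that add atoms: methacrylic anhydride, CC(=C)C(=O)OC(=O)C(C)=C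
Why: DMAP-catalysed acylation; the secondary C8 hydroxyl reacts while the tertiary C11 hydroxyl does not under these conditions.

Step 19
Reactants: 28 11-hydroxy-8β-(2-methylprop-2-enoyloxy)-1βH,7αH,10αH-guai-4-en-3-one
Product: 29 (1R,7S,8R,10S)-11-acetoxy-8-(2-methylprop-2-enoyloxy)guai-4-en-3-one
Conditions: Ac2O, Sc(OTf)3 (2 mol %), MeCN, −20 °C
Reagents that add atoms: acetic anhydride, CC(=O)OC(C)=O
Why: Lewis-acid-catalysed acetylation of a tertiary alcohol at low temperature, chosen to outrun ionisation of the tertiary centre and migration of the neighbouring methacrylate.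

## Compound list

1 | cyclopent-2-en-1-one | O=C1C=CCC1 | starting material
2 | 2-(tert-butyldimethylsilyloxy)cyclopenta-1,3-diene | CC(C)(C)[Si](C)(C)OC1=CCC=C1 | intermediate
3 | methyl (E)-pent-3-enoate | C/C=C/CC(=O)OC | starting material
4 | methyl (E)-2-diazopent-3-enoate | C/C=C/C(=[N+]=[N-])C(=O)OC | intermediate
5 | methyl 1-(tert-butyldimethylsilyloxy)-6-endo-[(E)-prop-1-enyl]bicyclo[3.1.0]hex-2-ene-6-carboxylate | COC(=O)[C@@]1(/C=C/C)[C@@H]2CC=C[C@]12O[Si](C)(C)C(C)(C)C | intermediate (not isolated)
6 | methyl 7-(tert-butyldimethylsilyloxy)-4-endo-methylbicyclo[3.2.1]octa-2,6-diene-2-carboxylate | COC(=O)C1=C[C@H](C)[C@H]2C[C@@H]1C(O[Si](C)(C)C(C)(C)C)=C2 | intermediate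
7 | methyl 4-endo-methyl-7-(trifluoromethylsulfonyloxy)bicyclo[3.2.1]octa-2,6-diene-2-carboxylate | COC(=O)C1=C[C@H](C)[C@H]2C[C@@H]1C(OS(=O)(=O)C(F)(F)F)=C2 | intermediate
8 | methyl 4-endo,7-dimethylbicyclo[3.2.1]octa-2,6-diene-2-carboxylate | COC(=O)C1=C[C@H](C)[C@H]2C[C@@H]1C(C)=C2 | intermediate
9 | 4-endo,7-dimethylbicyclo[3.2.1]octa-2,6-diene-2-carboxylic acid | OC(=O)C1=C[C@H](C)[C@H]2C[C@@H]1C(C)=C2 | intermediate
10 | 4-endo,7-dimethylbicyclo[3.2.1]octa-2,6-diene-2-carbonyl azide | [N-]=[N+]=NC(=O)C1=C[C@H](C)[C@H]2C[C@@H]1C(C)=C2 | intermediate (not isolated)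
11 | 2-isocyanato-4-endo,7-dimethylbicyclo[3.2.1]octa-2,6-diene | O=C=NC1=C[C@H](C)[C@H]2C[C@@H]1C(C)=C2 | intermediate (not isolated)
12 | (1R,4S,5R)-4,7-dimethylbicyclo[3.2.1]oct-6-en-2-one (4-methyl endo) | O=C1C[C@H](C)[C@H]2C[C@@H]1C(C)=C2 | intermediate
13 | 3-hydroxy-3-methylbutan-2-one | CC(=O)C(C)(C)O | starting material
14 | (E)-N'-(3-hydroxy-3-methylbutan-2-ylidene)-2,4,6-triisopropylbenzenesulfonohydrazide | CC(C)c1cc(C(C)C)c(c(c1)C(C)C)S(=O)(=O)N/N=C(\C)C(C)(C)O | intermediate
15 | dilithium 3-lithio-2-methylbut-3-en-2-olate (2-lithioalkene with lithium alkoxide) | [Li]C(=C)C(C)(C)O[Li] | intermediate (not isolated)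
16 | (1R,2S,4S,5R)-2-(3-hydroxy-3-methylbut-1-en-2-yl)-4,7-dimethylbicyclo[3.2.1]oct-6-en-2-ol (alkenyl and 4-methyl endo; 2-OH exo) | C=C(C(C)(C)O)[C@]1(O)C[C@H](C)[C@H]2C[C@@H]1C(C)=C2 | intermediate
17 | dipotassium dialkoxide of 16 | C=C(C(C)(C)[O-])[C@]1([O-])C[C@H](C)[C@H]2C[C@@H]1C(C)=C2.[K+].[K+] | intermediate (not isolated)
18 | dipotassium 11-oxido-1βH,5βH,10αH-guaia-3,7-dien-8-olate | [O-]C1=C(C(C)(C)[O-])C[C@@H]2C(C)=CC[C@@H]2[C@@H](C)C1.[K+].[K+] | intermediate (not isolated)
19 | 8,11-bis(triethylsilyloxy)-1βH,5βH,10αH-guaia-3,7-diene (cis-fused) | CC[Si](CC)(CC)OC1=C(C(C)(C)O[Si](CC)(CC)CC)C[C@@H]2C(C)=CC[C@@H]2[C@@H](C)C1 | intermediate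
20 | 11-(triethylsilyloxy)-1βH,5βH,7αH,10αH-guai-3-en-8-one | O=C1C[C@H](C)[C@H]2CC=C(C)[C@H]2C[C@@H]1C(C)(C)O[Si](CC)(CC)CC | intermediate
21 | 11-(triethylsilyloxy)-1βH,5βH,7αH,8αH,10αH-guai-3-en-8-ol (8β-OH) | O[C@@H]1C[C@H](C)[C@H]2CC=C(C)[C@H]2C[C@@H]1C(C)(C)O[Si](CC)(CC)CC | intermediate
22 | 8β,11-bis(triethylsilyloxy)-1βH,5βH,7αH,10αH-guai-3-ene | CC[Si](CC)(CC)O[C@@H]1C[C@H](C)[C@H]2CC=C(C)[C@H]2C[C@@H]1C(C)(C)O[Si](CC)(CC)CC | intermediate
23 | 8β,11-bis(triethylsilyloxy)-1βH,4βH,5βH,7αH,10αH-guaian-3β-ol | CC[Si](CC)(CC)O[C@@H]1C[C@H](C)[C@H]2C[C@H](O)[C@@H](C)[C@H]2C[C@@H]1C(C)(C)O[Si](CC)(CC)CC | intermediate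
24 | 8β,11-bis(triethylsilyloxy)-1βH,4βH,5βH,7αH,10αH-guaian-3-one | CC[Si](CC)(CC)O[C@@H]1C[C@H](C)[C@H]2CC(=O)[C@@H](C)[C@H]2C[C@@H]1C(C)(C)O[Si](CC)(CC)CC | intermediate
25 | 8β,11-bis(triethylsilyloxy)-3-(trimethylsilyloxy)-1βH,5βH,7αH,10αH-guai-3-ene | CC[Si](CC)(CC)O[C@@H]1C[C@H](C)[C@H]2CC(O[Si](C)(C)C)=C(C)[C@H]2C[C@@H]1C(C)(C)O[Si](CC)(CC)CC | intermediate (not isolated)
26 | 8β,11-bis(triethylsilyloxy)-1βH,7αH,10αH-guai-4-en-3-one | CC[Si](CC)(CC)O[C@@H]1C[C@H](C)[C@H]2CC(=O)C(C)=C2C[C@@H]1C(C)(C)O[Si](CC)(CC)CC | intermediate
27 | 8β,11-dihydroxy-1βH,7αH,10αH-guai-4-en-3-one | O[C@@H]1C[C@H](C)[C@H]2CC(=O)C(C)=C2C[C@@H]1C(C)(C)O | intermediate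
28 | 11-hydroxy-8β-(2-methylprop-2-enoyloxy)-1βH,7αH,10αH-guai-4-en-3-one | C=C(C)C(=O)O[C@@H]1C[C@H](C)[C@H]2CC(=O)C(C)=C2C[C@@H]1C(C)(C)O | intermediate
29 | (1R,7S,8R,10S)-11-acetoxy-8-(2-methylprop-2-enoyloxy)guai-4-en-3-one; [(5S,6R,8S,8aR)-5-(2-acetoxypropan-2-yl)-3,8-dimethyl-2-oxo-1,2,4,5,6,7,8,8a-octahydroazulen-6-yl] 2-methylprop-2-enoate | C=C(C)C(=O)O[C@@H]1C[C@H](C)[C@H]2CC(=O)C(C)=C2C[C@@H]1C(C)(C)OC(C)=O | target

## Step count and least certain steps

Total step count: 19. Longest linear sequence: 17 steps (from 1 or 3 to 29; step 8 lies on a side branch that joins at step 9).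

**Step 10 (key step).** The chelated dialkoxide may rearrange slowly, and at the temperature then needed the C1–C2 bond may break without ring closure (fragmentation or a [1,3] shift). The fallback is the neutral, thermal variant. From 16, both hydroxyls are silylated (TESOTf, 2,6-lutidine) to give the bis(triethylsilyl) ether F1. This is heated at about 200 °C in degassed o-dichlorobenzene in base-washed glass, where the siloxy-Cope rearrangement should give 19 directly, and the route is rejoined at 19.

**Step 9.** The facial selectivity of the addition may be poor or reversed: the vinylic methyl on C7 crowds the endo trajectory, while the two syn hydrogens crowd the exo one. Only the endo-alkenyl epimer can rearrange in step 10, so the outcome is read at once. The fallback delivers oxygen, not carbon, to the face that reagents prefer. From 12, a Horner–Wadsworth–Emmons reaction (trimethyl phosphonoacetate, NaH, THF) gives the exocyclic enoate F2. Copper-catalysed conjugate borylation (B2pin2, CuCl, NaOt-Bu, a bis-phosphine, MeOH) gives the tertiary boronate F3, and NaBO3 oxidation with retention gives the β-hydroxy ester F4. Its dianion (LDA) is aminomethylated with dimethylmethyleneammonium iodide to the Mannich base F5. Methylation and elimination (MeI, then DBU) give the α-methylene ester F6, and MeLi/CeCl3 converts the ester into the dimethyl carbinol, which is 16.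

**Step 11.** The β-silyloxy group may be lost from the enolate during the basic methanolysis, or the equilibrium at C7 may be less favourable than argued. The fallback forms the C7–C11 bond after the rearrangement, so that the electrophile entering from the open convex face is carbon and not a proton. From 12, vinylmagnesium bromide/CeCl3 gives the vinyl carbinol F7. KH/18-crown-6 followed by TMSCl gives the silyl enol ether F8. A Mukaiyama aldol reaction with acetone (TiCl4, CH2Cl2, −78 °C) gives the β-hydroxy ketone F9 with C11 on the β face, and TESOTf/2,6-lutidine converts it into 20.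

**Step 3.** The silyloxy diene may isomerise by a 1,5-hydrogen shift or dimerise before it is consumed, and stepwise opening of the donor–acceptor cyclopropane may erode the endo selectivity and the enantiomeric purity. The fallback carries the methyl group on the diene. From 4, the same catalysis with 2-methylcyclopenta-1,3-diene F10 (from the cracked commercial dimer, used as its mixture with the 1-methyl isomer) proceeds via the cyclopropane F11 and gives 8 directly. Steps 4 and 5 drop out, at the price of separating positional isomers.

**Step 16.** Enolisation or palladation may occur on the C2 side and give the C1=C2 enone, or an exocyclic methylene isomer may persist. The fallback uses halogenation instead of palladium. From 24, bromination at the more substituted α-carbon (PhNMe3Br3, THF, 0 °C) gives the bromo ketone F12, and dehydrobromination (Li2CO3, LiBr, DMF, 110 °C) gives 26.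

## Further compounds

F1 | step 10 | 4-endo,7-dimethyl-2-exo-(triethylsilyloxy)-2-endo-[3-methyl-3-(triethylsilyloxy)but-1-en-2-yl]bicyclo[3.2.1]oct-6-ene | C=C(C(C)(C)O[Si](CC)(CC)CC)[C@]1(O[Si](CC)(CC)CC)C[C@H](C)[C@H]2C[C@@H]1C(C)=C2
F2 | step 9 | methyl 2-(4-endo,7-dimethylbicyclo[3.2.1]oct-6-en-2-ylidene)acetate (E/Z mixture) | COC(=O)C=C1C[C@H](C)[C@H]2C[C@@H]1C(C)=C2
F3 | step 9 | methyl 2-[4-endo,7-dimethyl-2-exo-(4,4,5,5-tetramethyl-1,3,2-dioxaborolan-2-yl)bicyclo[3.2.1]oct-6-en-2-endo-yl]acetate | COC(=O)C[C@]1(B3OC(C)(C)C(C)(C)O3)C[C@H](C)[C@H]2C[C@@H]1C(C)=C2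
F4 | step 9 | methyl 2-(2-exo-hydroxy-4-endo,7-dimethylbicyclo[3.2.1]oct-6-en-2-endo-yl)acetate | COC(=O)C[C@]1(O)C[C@H](C)[C@H]2C[C@@H]1C(C)=C2
F5 | step 9 | methyl 3-(dimethylamino)-2-(2-exo-hydroxy-4-endo,7-dimethylbicyclo[3.2.1]oct-6-en-2-endo-yl)propanoate | COC(=O)C(CN(C)C)[C@]1(O)C[C@H](C)[C@H]2C[C@@H]1C(C)=C2
F6 | step 9 | methyl 2-(2-exo-hydroxy-4-endo,7-dimethylbicyclo[3.2.1]oct-6-en-2-endo-yl)prop-2-enoate | COC(=O)C(=C)[C@]1(O)C[C@H](C)[C@H]2C[C@@H]1C(C)=C2
F7 | step 11 | 2-endo-ethenyl-4-endo,7-dimethylbicyclo[3.2.1]oct-6-en-2-exo-ol | C=C[C@]1(O)C[C@H](C)[C@H]2C[C@@H]1C(C)=C2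
F8 | step 11 | cis-fused 3,8-dimethyl-6-(trimethylsilyloxy)-1,3a,4,7,8,8a-hexahydroazulene | C[Si](C)(C)OC1=CC[C@@H]2C(C)=CC[C@@H]2[C@@H](C)C1
F9 | step 11 | 11-hydroxy-1βH,5βH,7αH,10αH-guai-3-en-8-one | O=C1C[C@H](C)[C@H]2CC=C(C)[C@H]2C[C@@H]1C(C)(C)O
F10 | step 3 | 2-methylcyclopenta-1,3-diene | CC1=CCC=C1
F11 | step 3 | methyl 1-methyl-6-endo-[(E)-prop-1-enyl]bicyclo[3.1.0]hex-2-ene-6-carboxylate | COC(=O)[C@@]1(/C=C/C)[C@@H]2CC=C[C@]12C
F12 | step 16 | 4-bromo-8β,11-bis(triethylsilyloxy)-1βH,5βH,7αH,10αH-guaian-3-one | CC[Si](CC)(CC)O[C@@H]1C[C@H](C)[C@H]2CC(=O)C(C)(Br)[C@H]2C[C@@H]1C(C)(C)O[Si](CC)(CC)CC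
A1 | alternative 1 | 11-acetoxy-8-(tert-butyldimethylsilyloxy)guaia-1(10),4-dien-3-one | CC(C)(C)[Si](C)(C)O[C@@H]1CC(C)=C2CC(=O)C(C)=C2C[C@@H]1C(C)(C)OC(C)=O
A2 | alternative 1 | 5-(2-acetoxypropan-2-yl)-6-(tert-butyldimethylsilyloxy)-8-methyldeca-8,9-dien-2-yne | C=C=C(C)C[C@@H](O[Si](C)(C)C(C)(C)C)[C@H](CC#CC)C(C)(C)OC(C)=O
A3 | alternative 2 | 8,11-dihydroxyguai-4-en-3-one (identical with 27) | O[C@@H]1C[C@H](C)[C@H]2CC(=O)C(C)=C2C[C@@H]1C(C)(C)O
A4 | alternative 2 | 3-[2-methyl-3-(3-methylbut-2-enyl)-4-oxocyclopent-2-en-1-yl]butanal | O=CC[C@H](C)[C@H]1CC(=O)C(C)=C1CC=C(C)C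
A5 | alternative 3 | methyl 3,8-bis(tert-butyldimethylsilyloxy)-10-methyl-containing guaia-1(5),7-diene-7-carboxylate (C11 as the ester carbon) | COC(=O)C1=C(O[Si](C)(C)C(C)(C)C)C[C@H](C)C2=C(C1)[C@H](C)[C@H](O[Si](C)(C)C(C)(C)C)C2
A6 | alternative 3 | tert-butyl[(E)-4-ethylidene-2-methyl-3-methylidenecyclopentyl]oxydimethylsilane | C=C1[C@H](C)[C@H](O[Si](C)(C)C(C)(C)C)C/C1=C\C
A7 | alternative 3 | methyl 3-(tert-butyldimethylsilyloxy)-2-diazobut-3-enoate | COC(=O)C(=[N+]=[N-])C(=C)O[Si](C)(C)C(C)(C)C
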